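The target is an 8,11-diacylated guai-4-en-3-one (guaiane numbering: C3 ketone, C4 methyl-bearing olefin carbon, C5 and C1 ring-fusion carbons). The route rests on disconnecting the cyclopentenone at C3–C4 and C1–C5, which turns the bicycle into an open-chain enoate (C1=C2–C3) tethered to a 2-butynyl group (C4≡C5). A nickel-catalysed reductive [3+2] cycloaddition should close the seven- and the five-membered ring in one operation, set C1 and deliver the enone directly, with the ester methoxide as leaving group. The C8/C11 diol is held as a temporary acetonide that bends the tether for the seven-membered closure. The chain comes from (R)-citronellal and an Evans syn-aldol.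

Key step: step 8

Remark: guaiane numbering (C1–C11) is used for the carbon atoms throughout, also in the open-chain intermediates.
Assumption: commercial (R)-citronellal of high enantiomeric purity is used; diastereomers arising from any antipode are removed at the aldol stage.

Step 1
Reactants: 1 hex-4-ynoic acid; 2 (4S)-4-benzyl-1,3-oxazolidin-2-one
Product: 3 (4S)-4-benzyl-3-(hex-4-ynoyl)-1,3-oxazolidin-2-one
Conditions: DCC, DMAP (cat.), CH2Cl2, 0 °C to rt
Reagents that add atoms: none
Why: Carbodiimide activation with DMAP as acyl-transfer catalyst (Steglich-type N-acylation) should acylate the oxazolidinone without strong base, and no stereocentre is touched.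

Step 2
Reactants: 3 (4S)-4-benzyl-3-(hex-4-ynoyl)-1,3-oxazolidin-2-one; 4 (R)-citronellal
Product: 6 (4S)-4-benzyl-3-[(2S,3R,5R)-2-(but-2-yn-1-yl)-3-hydroxy-5,9-dimethyldec-8-enoyl]-1,3-oxazolidin-2-one, via Z-dibutylboron enolate 5 (not isolated)
Conditions: Bu2BOTf, iPr2NEt, CH2Cl2, 0 °C; then 4, −78 to 0 °C; work-up pH 7 buffer, MeOH, H2O2
Reagents that add atoms: none
Why: In this Evans syn-aldol the Z-boron enolate should react through a closed Zimmerman–Traxler chair on the face opposite to the benzyl group, which sets C7 (S) and C8 (R) together under auxiliary control, the remote C10 methyl of the aldehyde having little influence.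

Step 3
Reactants: 6 aldol adduct
Product: 7 methyl (2S,3R,5R)-2-(but-2-yn-1-yl)-3-hydroxy-5,9-dimethyldec-8-enoate
Conditions: MeOMgBr (from MeMgBr and MeOH), CH2Cl2/MeOH, 0 °C
Reagents that add atoms: methanol, CO, delivered as bromomagnesium methoxide, C[O-].[Mg+2].[Br-]
Why: Transesterification by the magnesium alkoxide at the exocyclic imide carbonyl of the chelated aldolate should release the auxiliary without retro-aldol cleavage or epimerisation at C7.

Step 4
Reactants: 7 methyl ester
Product: 9 (3S,4R,6R)-3-(but-2-yn-1-yl)-2,6,10-trimethylundec-9-ene-2,4-diol, via methyl ketone 8 (not isolated)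
Conditions: MeMgBr (5 equiv), THF, 0 °C to rt; aq. NH4Cl
Reagents that add atoms: methylmagnesium bromide, C[Mg]Br
Why: Double Grignard addition to the ester through the methyl ketone should give the C11 dimethylcarbinol, and no new stereocentre is formed.

Step 5
Reactants: 9 diol
Product: 10 (5S,6R)-5-(but-2-yn-1-yl)-6-[(2R)-2,6-dimethylhept-5-en-1-yl]-2,2,4,4-tetramethyl-1,3-dioxane
Conditions: 2-methoxypropene, PPTS (cat.), CH2Cl2, 0 °C to rt
Reagents that add atoms: 2-methoxypropene, COC(C)=C
Why: Acid-catalysed ketalisation with the enol ether should trap the hindered 1,3-diol kinetically as its acetonide, which protects both hydroxyls and fixes the C6 and C9 arms gauche on one six-membered ring.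

Step 6
Reactants: 10 acetonide
Product: 11 methyl (4R)-5-[(4R,5S)-5-(but-2-yn-1-yl)-2,2,6,6-tetramethyl-1,3-dioxan-4-yl]-4-methylpentanoate
Conditions: O3 (to first persistence), NaOH (2.5 M in MeOH), CH2Cl2, −78 °C
Reagents that add atoms: ozone, [O-][O+]=O; methanol, CO
Why: Ozonolysis in methanolic sodium hydroxide should cleave the electron-rich trisubstituted alkene much faster than the internal alkyne and oxidise the C3 terminus in the same pot to the methyl ester, while the acetonide is stable to base.

Step 7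
Reactants: 11 saturated methyl ester
Product: 14 methyl (2E,4S)-5-[(4R,5S)-5-(but-2-yn-1-yl)-2,2,6,6-tetramethyl-1,3-dioxan-4-yl]-4-methylpent-2-enoate, via lithium ester enolate 12 (not isolated), via α-phenylselanyl ester 13 (not isolated)
Conditions: LiN(iPr)2, THF, −78 °C; PhSeBr, −78 °C; then H2O2 (30%), pyridine, CH2Cl2, 0 °C to rt
Reagents that add atoms: none
Why: α-Selenenylation of the ester enolate followed by selenoxide syn-elimination should give the E-enoate (C1=C2) without touching the C10 stereocentre.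

Step 8
Reactants: 14 enoate–alkyne
Product: 15 (1R,7S,8R,10S)-8,11-(isopropylidenedioxy)guai-4-en-3-one, the acetonide of 16
Conditions: Ni(cod)2 (20 mol%), PBu3 (40 mol%), Et3B (3 equiv), MeOH/THF, 50 °C, 0.01 M, slow addition of 14
Reagents that add atoms: none
Why: Zerovalent nickel couples the enoate and the alkyne by oxidative cyclisation to a nickelacycle, which forms the C1–C5 bond; methanol protonates the nickel enolate at C2, the alkenylnickel at C4 adds to the ester carbonyl and expels methoxide to form the C3–C4 bond and the enone, and Et3B returns divalent nickel to the zerovalent state. The closest known reactions are the nickel-catalysed reductive [3+2] cycloaddition of enoates with alkynes to cyclopentenones and the intramolecular [3+2] of alkynyl enals; a seven-membered closure is the extension asked of it here. The cycloheptane closes in a 7-exo mode (exo to both the alkene and the alkyne) and the cyclopentenone in a 5-exo-trig acylation. C1 is set in the oxidative cyclisation under control of C10: with the C10–H bond eclipsing the enoate (minimal A(1,3) strain) and the alkyne arriving from the C9 side, the methyl group should end up cis to H1 and trans to C2, as in the target. The step needs cyclisation to beat intermolecular coupling and premature protonation of the alkenylnickel; the acetonide, which holds the C6 and C9 arms gauche, together with high dilution, should secure this, and the tether allows only C5 to reach C1.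

Step 9
Reactants: 15 acetonide
Product: 16 (5S,6R,8S,8aR)-6-hydroxy-5-(2-hydroxypropan-2-yl)-3,8-dimethyl-4,5,6,7,8,8a-hexahydroazulen-2(1H)-one
Conditions: AcOH/H2O/THF (3:1:1), 40 °C
Reagents that add atoms: none
Why: Mild acid-catalysed acetal hydrolysis should remove the strained acetonide while the enone and the tertiary alcohol survive at this acidity.

Step 10
Reactants: 16 diol
Product: 17 (5S,6R,8S,8aR)-5-(2-hydroxypropan-2-yl)-3,8-dimethyl-2-oxo-1,2,4,5,6,7,8,8a-octahydroazulen-6-yl propanoate
Conditions: (EtCO)2O (1.2 equiv), Et3N, DMAP (cat.), CH2Cl2, 0 °C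
Reagents that add atoms: propanoic anhydride, CCC(=O)OC(=O)CC
Why: In this DMAP-catalysed esterification the secondary C8 hydroxyl should be acylated much faster than the hindered tertiary C11 hydroxyl.

Step 11
Reactants: 17 mono-propanoate
Product: 18 (5S,6R,8S,8aR)-5-(2-acetoxypropan-2-yl)-3,8-dimethyl-2-oxo-1,2,4,5,6,7,8,8a-octahydroazulen-6-yl propanoate (target)
Conditions: Ac2O (excess), DMAP (1 equiv), Et3N, CH2Cl2, 40 °C
Reagents that add atoms: acetic anhydride, CC(=O)OC(C)=O
Why: Acylation through the acetylpyridinium ion (Steglich-type esterification of a hindered alcohol) should acetylate the tertiary hydroxyl under basic, non-ionising conditions that avoid dehydration and leave the propanoate in place.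

Compound list
1 | hex-4-ynoic acid | CC#CCCC(=O)O | starting material
2 | (4S)-4-benzyl-1,3-oxazolidin-2-one | O=C1N[C@@H](Cc2ccccc2)CO1 | starting material
3 | (4S)-4-benzyl-3-(hex-4-ynoyl)-1,3-oxazolidin-2-one | CC#CCCC(=O)N1[C@@H](Cc2ccccc2)COC1=O | intermediate
4 | (R)-citronellal, (3R)-3,7-dimethyloct-6-enal | C[C@H](CCC=C(C)C)CC=O | starting material
5 | Z-dibutylboron enolate of 3 | CC#CC/C=C(\OB(CCCC)CCCC)N1[C@@H](Cc2ccccc2)COC1=O | intermediate (not isolated)
6 | (4S)-4-benzyl-3-[(2S,3R,5R)-2-(but-2-yn-1-yl)-3-hydroxy-5,9-dimethyldec-8-enoyl]-1,3-oxazolidin-2-one | CC#CC[C@@H]([C@H](O)C[C@H](C)CCC=C(C)C)C(=O)N1[C@@H](Cc2ccccc2)COC1=O | intermediate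
7 | methyl (2S,3R,5R)-2-(but-2-yn-1-yl)-3-hydroxy-5,9-dimethyldec-8-enoate | CC#CC[C@@H]([C@H](O)C[C@H](C)CCC=C(C)C)C(=O)OC | intermediate
8 | (3S,4R,6R)-3-(but-2-yn-1-yl)-4-hydroxy-6,10-dimethylundec-9-en-2-one | CC#CC[C@@H]([C@H](O)C[C@H](C)CCC=C(C)C)C(C)=O | intermediate (not isolated)
9 | (3S,4R,6R)-3-(but-2-yn-1-yl)-2,6,10-trimethylundec-9-ene-2,4-diol | CC#CC[C@@H]([C@H](O)C[C@H](C)CCC=C(C)C)C(C)(C)O | intermediate
10 | (5S,6R)-5-(but-2-yn-1-yl)-6-[(2R)-2,6-dimethylhept-5-en-1-yl]-2,2,4,4-tetramethyl-1,3-dioxane | CC#CC[C@H]1[C@@H](C[C@H](C)CCC=C(C)C)OC(C)(C)OC1(C)C | intermediate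
11 | methyl (4R)-5-[(4R,5S)-5-(but-2-yn-1-yl)-2,2,6,6-tetramethyl-1,3-dioxan-4-yl]-4-methylpentanoate | CC#CC[C@H]1[C@@H](C[C@H](C)CCC(=O)OC)OC(C)(C)OC1(C)C | intermediate
12 | lithium enolate of 11 | CC#CC[C@H]1[C@@H](C[C@H](C)CC=C([O-])OC)OC(C)(C)OC1(C)C.[Li+] | intermediate (not isolated)
13 | 2-(phenylselanyl) derivative of 11 (both C2 epimers) | CC#CC[C@H]1[C@@H](C[C@H](C)CC([Se]c2ccccc2)C(=O)OC)OC(C)(C)OC1(C)C | intermediate (not isolated)
14 | methyl (2E,4S)-5-[(4R,5S)-5-(but-2-yn-1-yl)-2,2,6,6-tetramethyl-1,3-dioxan-4-yl]-4-methylpent-2-enoate | CC#CC[C@H]1[C@@H](C[C@H](C)/C=C/C(=O)OC)OC(C)(C)OC1(C)C | intermediate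
15 | (1R,7S,8R,10S)-8,11-(isopropylidenedioxy)guai-4-en-3-one (acetonide of 16, 1,3-dioxane cis-fused at C7–C8) | CC1(C)O[C@@H]2C[C@H](C)[C@H]3CC(=O)C(C)=C3C[C@@H]2C(C)(C)O1 | intermediate
16 | (5S,6R,8S,8aR)-6-hydroxy-5-(2-hydroxypropan-2-yl)-3,8-dimethyl-4,5,6,7,8,8a-hexahydroazulen-2(1H)-one | O[C@@H]1C[C@H](C)[C@H]2CC(=O)C(C)=C2C[C@@H]1C(C)(C)O | intermediate
17 | (5S,6R,8S,8aR)-5-(2-hydroxypropan-2-yl)-3,8-dimethyl-2-oxo-1,2,4,5,6,7,8,8a-octahydroazulen-6-yl propanoate | CCC(=O)O[C@@H]1C[C@H](C)[C@H]2CC(=O)C(C)=C2C[C@@H]1C(C)(C)O | intermediate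
18 | (5S,6R,8S,8aR)-5-(2-acetoxypropan-2-yl)-3,8-dimethyl-2-oxo-1,2,4,5,6,7,8,8a-octahydroazulen-6-yl propanoate | CCC(=O)O[C@@H]1C[C@H](C)[C@H]2CC(=O)C(C)=C2C[C@@H]1C(C)(C)OC(C)=O | target

Total step count: 11. Longest linear sequence: 11 steps (1 to 18; 2 and 4 enter in steps 1 and 2).

Steps most likely to fail

Step 8. The oxidative cyclisation may not close the seven-membered ring, so that the substrate oligomerises or is only reduced. The alkenylnickel may also be protonated before it acylates, or the facial selectivity at C1 may be poor. The fallback sets out from 11 and comes back at 15. Saponification (LiOH, THF/H2O) should give (4R)-5-[(4R,5S)-5-(but-2-yn-1-yl)-2,2,6,6-tetramethyl-1,3-dioxan-4-yl]-4-methylpentanoic acid F1. Oxidative decarboxylation (Pb(OAc)4, Cu(OAc)2 (cat.), pyridine, benzene, 80 °C) should then give the 1,8-enyne (5S,6R)-5-(but-2-yn-1-yl)-2,2,4,4-tetramethyl-6-[(2S)-2-methylbut-3-en-1-yl]-1,3-dioxane F2. An intramolecular Pauson–Khand reaction (Co2(CO)8 (cat.), tetramethylthiourea, CO (1 atm), benzene, 70 °C) would close both rings, with carbon monoxide supplying C3, and give 15.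

Step 6. Ozone may attack the triple bond once the alkene is consumed, or the oxidation may stop short of the ester. The fallback sets out from 10 and comes back at 11. Dihydroxylation (OsO4 (cat.), N-methylmorpholine N-oxide, acetone/H2O), to which the alkyne is inert, should give (6R)-7-[(4R,5S)-5-(but-2-yn-1-yl)-2,2,6,6-tetramethyl-1,3-dioxan-4-yl]-2,6-dimethylheptane-2,3-diol F3 as both C3 epimers. Glycol cleavage (NaIO4, THF/H2O) should give (4R)-5-[(4R,5S)-5-(but-2-yn-1-yl)-2,2,6,6-tetramethyl-1,3-dioxan-4-yl]-4-methylpentanal F4. Oxidative esterification (pyridinium dichromate, (C5H5NH)2Cr2O7, MeOH, DMF) would then give 11.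

Step 4. Enolisation of the ester or of the intermediate ketone, and retro-aldol cleavage of the magnesium aldolate, may compete with the double addition. The fallback sets out from 6, bypasses 7 and comes back at 9. Transamidation (AlMe3, MeNH(OMe)·HCl, CH2Cl2, 0 °C) should give the Weinreb amide (2S,3R,5R)-2-(but-2-yn-1-yl)-3-hydroxy-N-methoxy-N,5,9-trimethyldec-8-enamide F5. A single addition of MeMgBr, stopped at the stable chelate, should give methyl ketone 8, which is isolated here. Addition of the non-basic organocerium reagent (MeLi, CeCl3, THF, −78 °C) would then give 9.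

Further compounds
F1 | step 8 | (4R)-5-[(4R,5S)-5-(but-2-yn-1-yl)-2,2,6,6-tetramethyl-1,3-dioxan-4-yl]-4-methylpentanoic acid | CC#CC[C@H]1[C@@H](C[C@H](C)CCC(=O)O)OC(C)(C)OC1(C)C
F2 | step 8 | (5S,6R)-5-(but-2-yn-1-yl)-2,2,4,4-tetramethyl-6-[(2S)-2-methylbut-3-en-1-yl]-1,3-dioxane | CC#CC[C@H]1[C@@H](C[C@H](C)C=C)OC(C)(C)OC1(C)C
F3 | step 6 | (6R)-7-[(4R,5S)-5-(but-2-yn-1-yl)-2,2,6,6-tetramethyl-1,3-dioxan-4-yl]-2,6-dimethylheptane-2,3-diol (both C3 epimers) | CC#CC[C@H]1[C@@H](C[C@H](C)CCC(O)C(C)(C)O)OC(C)(C)OC1(C)C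
F4 | step 6 | (4R)-5-[(4R,5S)-5-(but-2-yn-1-yl)-2,2,6,6-tetramethyl-1,3-dioxan-4-yl]-4-methylpentanal | CC#CC[C@H]1[C@@H](C[C@H](C)CCC=O)OC(C)(C)OC1(C)C
F5 | step 4 | (2S,3R,5R)-2-(but-2-yn-1-yl)-3-hydroxy-N-methoxy-N,5,9-trimethyldec-8-enamide | CC#CC[C@@H]([C@H](O)C[C@H](C)CCC=C(C)C)C(=O)N(C)OC
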